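**Retrosynthetic overview**

- The strategy rests on the C1–C8 bond. The gem-dimethyl carbon C8 sits on the acyl-bearing bridgehead C1 (flanked by the C2 and C9 carbonyls), and C6–C7(prenyl)–C8 on C5 is a lavandulyl unit; cutting C1–C8 therefore opens the bicyclo[3.3.1]nonane to a dearomatised acylphloroglucinol ring (C1–C5 plus C9) carrying prenyl and lavandulyl on its quaternary C5.
- Ring B (C1–C5, C9) is the ring of purchased methyl 2,4,6-trihydroxybenzoate, which is acylated, C-prenylated and then dearomatised by C-alkylation with (S)-lavandulyl triflate. Ring A (C1, C8, C7, C6, C5, C9) is closed last by an acid-triggered cation–enol cyclisation.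
- The methyl ester occupies C3 through these steps and is then removed; the acid-sensitive 3-hydroxy-3-methylbutyl chain goes onto C3 at the very end by reductive alkylation.
- Stereochemistry: the acyl centre is bought with (R)-2-methylbutanoic acid, C7 comes from auxiliary-made (S)-lavandulol, C5 is sorted by separating epimers, and C1 follows from C5 in the ring closure.

Key step: step 9

Remark: the enolised polycarbonyl compounds are drawn as one tautomer each and the equilibrating tautomers are treated as one compound; C1–C9 are the bicyclo[3.3.1]nonane atoms of the target.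

Step 1
Reactants: 1 (R)-2-methylbutanoic acid
Product: 2 (R)-2-methylbutanoyl chloride
Conditions: (COCl)2, cat. N,N-dimethylformamide, CH2Cl2, 0 °C to rt; solvent distilled off, used crude
Reagents that add atoms: oxalyl chloride, O=C(Cl)C(=O)Cl
Why: Acid chloride formation through the chloroiminium (Vilsmeier-type) intermediate runs without base, so the α-stereocentre has no ketene or enolate pathway by which to racemise.

Step 2
Reactants: 2 (R)-2-methylbutanoyl chloride, 3 methyl 2,4,6-trihydroxybenzoate
Product: 4 methyl 2,4,6-trihydroxy-3-[(2R)-2-methylbutanoyl]benzoate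
Conditions: AlCl3 (4 equiv), CH2Cl2/PhNO2, 0 °C to rt
Reagents that add atoms: none
Why: Friedel–Crafts C-acylation at one of the two equivalent free ring carbons should stop at mono-acylation because the aluminium-chelated product is deactivated, and the low temperature is chosen to keep the α-centre intact.

Step 3
Reactants: 4 methyl 2,4,6-trihydroxy-3-[(2R)-2-methylbutanoyl]benzoate, 5 prenyl bromide (1-bromo-3-methylbut-2-ene)
Product: 6 methyl 2,4,6-trihydroxy-3-[(2R)-2-methylbutanoyl]-5-(3-methylbut-2-en-1-yl)benzoate
Conditions: 10% aq. KOH, 0 °C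
Reagents that add atoms: none
Why: C-alkylation of the phenolate with the allylic bromide is favoured in water, where hydrogen bonding masks the oxygens, and only one ring carbon is still unsubstituted.

Step 4
Reactants: 7 (S)-4-benzyl-2-oxazolidinone, 8 3-methylbut-2-enoyl chloride
Product: 9 (4S)-4-benzyl-3-(3-methylbut-2-enoyl)oxazolidin-2-one
Conditions: n-BuLi, THF, −78 °C; then 8, −78 to 0 °C
Reagents that add atoms: none
Why: N-acylation of the lithiated oxazolidinone by the acid chloride is the standard way to make the imide.

Step 5
Reactants: 9 (4S)-4-benzyl-3-(3-methylbut-2-enoyl)oxazolidin-2-one, 5 prenyl bromide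
Product: 10 (4S)-4-benzyl-3-[(2S)-5-methyl-2-(prop-1-en-2-yl)hex-4-enoyl]oxazolidin-2-one
Conditions: NaN(SiMe3)2, THF, −78 °C; then 5, −78 to −40 °C
Reagents that add atoms: none
Why: γ-Deprotonation gives the chelated Z-dienolate, which is alkylated at its α-carbon (deconjugative Evans alkylation) on the face away from the benzyl group, and this sets the (2S) centre.

Step 6
Reactants: 10 (4S)-4-benzyl-3-[(2S)-5-methyl-2-(prop-1-en-2-yl)hex-4-enoyl]oxazolidin-2-one
Product: 11 (S)-lavandulol, (2S)-5-methyl-2-(prop-1-en-2-yl)hex-4-en-1-ol
Conditions: LiBH4, H2O (1 equiv), Et2O, 0 °C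
Reagents that add atoms: none
Why: Borohydride reduction at the exocyclic imide carbonyl releases the primary alcohol and the intact auxiliary without base strong enough to epimerise or conjugate the β,γ-unsaturated centre.

Step 7
Reactants: 11 (S)-lavandulol
Product: 12 (S)-lavandulyl triflate, (2S)-5-methyl-2-(prop-1-en-2-yl)hex-4-en-1-yl trifluoromethanesulfonate
Conditions: Tf2O, 2,6-di-tert-butyl-4-methylpyridine, CH2Cl2, −78 °C; cold pentane/silica filtration, used at once
Reagents that add atoms: triflic anhydride, O=S(=O)(OS(=O)(=O)C(F)(F)F)C(F)(F)F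
Why: O-Sulfonylation of the primary alcohol with a non-nucleophilic base at low temperature gives the reactive triflate without ionisation, elimination or change at the stereocentre.

Step 8
Reactants: 6 methyl 2,4,6-trihydroxy-3-[(2R)-2-methylbutanoyl]-5-(3-methylbut-2-en-1-yl)benzoate, 12 (S)-lavandulyl triflate
Product: 13 methyl (3S)-2,6-dihydroxy-5-[(2R)-2-methylbutanoyl]-3-(3-methylbut-2-en-1-yl)-3-[(2R)-5-methyl-2-(prop-1-en-2-yl)hex-4-en-1-yl]-4-oxocyclohexa-1,5-diene-1-carboxylate (the lavandulyl centre is spatially unchanged; its descriptor changes by priority only)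
Conditions: LiN(SiMe3)2 (3.1 equiv), THF, 0 °C; then 12, 0 °C to rt; chromatographic separation of the C5 epimers
Reagents that add atoms: none
Why: Dearomative C-alkylation (SN2 on the primary triflate) should occur at the prenyl-bearing carbon, the most nucleophilic carbon of the lithium trianion since the other two ring carbons carry acyl groups; the new quaternary centre C5 forms without facial control, so the epimer shown is isolated from its C5 epimer by chromatography.

Step 9
Reactants: 13 the dearomatised 6-prenyl-6-lavandulyl precursor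
Product: 14 methyl (1R,5S,7R)-4-hydroxy-8,8-dimethyl-1-[(2R)-2-methylbutanoyl]-5,7-bis(3-methylbut-2-en-1-yl)-2,9-dioxobicyclo[3.3.1]non-3-ene-3-carboxylate (C7 prenyl equatorial on ring A)
Conditions: HCOOH, rt, dark
Reagents that add atoms: none
Why: Proposed new method: formic acid protonates the 1,1-disubstituted isopropenyl alkene in the Markovnikov sense to the tertiary C8 cation, which is captured by the enol carbon C1 of the chelated acyl-triketone, and loss of the enol proton leaves the C2 ketone. The closest known reaction type is the formic acid-mediated cation–enol cyclisation of dearomatised prenylated acylphloroglucinols, which closes at an alkyl-bearing ring carbon and gives type B cores; closure at the acyl-bearing carbon to the type A core is not established. Ring A (C1, C8, C7, C6, C5, C9) closes as a six-membered ring by intramolecular C-alkylation of the enol (6-enolendo if the C9 enol reacts) through a chair that places the C7 prenyl group equatorial. The only new stereocentre, C1, is dictated by C5, because the three-atom tether can reach C1 only on the ring face from which it hangs. The step needs attack at C1 rather than C3 and C- rather than O-alkylation: with the C5/C7 relationship of 13 the equatorial-prenyl chair exists only for closure at C1, and a tertiary alkyl enol ether from O-capture should re-ionise in the acid and drain to the C–C product. The open risks are protonation of the two prenyl alkenes and the low nucleophilicity of the triacylmethane carbon.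

Step 10
Reactants: 14 the bicyclic C3 methyl ester
Product: 16 (1S,5S,7R)-4-hydroxy-8,8-dimethyl-1-[(2R)-2-methylbutanoyl]-5,7-bis(3-methylbut-2-en-1-yl)bicyclo[3.3.1]non-3-ene-2,9-dione, via C3 carboxylic acid 15 (not isolated)
Conditions: LiCl, DMSO, H2O, 120 °C
Reagents that add atoms: none
Why: Krapcho dealkoxycarbonylation, in which chloride demethylates the vinylogous β-keto ester by SN2 attack and the β-keto acid loses CO2, leaves the quaternary and remote stereocentres untouched (the C1 descriptor changes by priority only).

Step 11
Reactants: 17 3-methylbutane-1,3-diol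
Product: 18 3-hydroxy-3-methylbutanal
Conditions: 2,2,6,6-tetramethylpiperidin-1-oxyl (10 mol %), PhI(OAc)2, CH2Cl2, rt; used fresh
Reagents that add atoms: none
Why: Oxoammonium-mediated oxidation takes only the primary alcohol, since the tertiary alcohol cannot be oxidised and without water the aldehyde is not carried on to the acid.

Step 12
Reactants: 16 the C3-unsubstituted trione, 18 3-hydroxy-3-methylbutanal
Product: 20 (1S,5S,7R)-4-hydroxy-3-(3-hydroxy-3-methylbutyl)-8,8-dimethyl-1-[(2R)-2-methylbutanoyl]-5,7-bis(3-methylbut-2-en-1-yl)bicyclo[3.3.1]non-3-ene-2,9-dione (CNP0326306.1), via C3 alkylidene trione 19 (not isolated)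
Conditions: L-proline (20 mol %), diethyl 2,6-dimethyl-1,4-dihydropyridine-3,5-dicarboxylate (Hantzsch ester), CH2Cl2, rt
Reagents that add atoms: none
Why: Organocatalytic three-component reductive alkylation of a cyclic 1,3-dione, that is a proline-mediated Knoevenagel condensation at C3 (the only enolisable ring carbon) followed by conjugate hydride transfer from the dihydropyridine to the alkylidene trione, forms the C3–C bond without creating a stereocentre.

**Compound list**

1 | (R)-2-methylbutanoic acid | CC[C@@H](C)C(=O)O | starting material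
2 | (R)-2-methylbutanoyl chloride | CC[C@@H](C)C(=O)Cl | intermediate
3 | methyl 2,4,6-trihydroxybenzoate | COC(=O)c1c(O)cc(O)cc1O | starting material
4 | methyl 2,4,6-trihydroxy-3-[(2R)-2-methylbutanoyl]benzoate | CC[C@@H](C)C(=O)c1c(O)cc(O)c(C(=O)OC)c1O | intermediate
5 | prenyl bromide (1-bromo-3-methylbut-2-ene) | CC(C)=CCBr | starting material
6 | methyl 2,4,6-trihydroxy-3-[(2R)-2-methylbutanoyl]-5-(3-methylbut-2-en-1-yl)benzoate | CC[C@@H](C)C(=O)c1c(O)c(CC=C(C)C)c(O)c(C(=O)OC)c1O | intermediate
7 | (S)-4-benzyl-2-oxazolidinone | O=C1N[C@@H](Cc2ccccc2)CO1 | starting material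
8 | 3-methylbut-2-enoyl chloride | CC(C)=CC(=O)Cl | starting material
9 | (4S)-4-benzyl-3-(3-methylbut-2-enoyl)oxazolidin-2-one | CC(C)=CC(=O)N1[C@@H](Cc2ccccc2)COC1=O | intermediate
10 | (4S)-4-benzyl-3-[(2S)-5-methyl-2-(prop-1-en-2-yl)hex-4-enoyl]oxazolidin-2-one | O=C([C@@H](CC=C(C)C)C(C)=C)N1[C@@H](Cc2ccccc2)COC1=O | intermediate
11 | (S)-lavandulol, (2S)-5-methyl-2-(prop-1-en-2-yl)hex-4-en-1-ol | OC[C@@H](CC=C(C)C)C(C)=C | intermediate
12 | (S)-lavandulyl triflate | O=S(=O)(OC[C@@H](CC=C(C)C)C(C)=C)C(F)(F)F | intermediate
13 | methyl (3S)-2,6-dihydroxy-5-[(2R)-2-methylbutanoyl]-3-(3-methylbut-2-en-1-yl)-3-[(2R)-5-methyl-2-(prop-1-en-2-yl)hex-4-en-1-yl]-4-oxocyclohexa-1,5-diene-1-carboxylate | CC[C@@H](C)C(=O)C1=C(O)C(C(=O)OC)=C(O)[C@](CC=C(C)C)(C[C@@H](CC=C(C)C)C(C)=C)C1=O | intermediate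
14 | methyl (1R,5S,7R)-4-hydroxy-8,8-dimethyl-1-[(2R)-2-methylbutanoyl]-5,7-bis(3-methylbut-2-en-1-yl)-2,9-dioxobicyclo[3.3.1]non-3-ene-3-carboxylate | CC[C@@H](C)C(=O)[C@]12C(=O)C(C(=O)OC)=C(O)[C@](CC=C(C)C)(C[C@@H](CC=C(C)C)C1(C)C)C2=O | intermediate
15 | C3 carboxylic acid corresponding to 14 (stereocentres as in 14) | CC[C@@H](C)C(=O)[C@]12C(=O)C(C(=O)O)=C(O)[C@](CC=C(C)C)(C[C@@H](CC=C(C)C)C1(C)C)C2=O | intermediate
16 | (1S,5S,7R)-4-hydroxy-8,8-dimethyl-1-[(2R)-2-methylbutanoyl]-5,7-bis(3-methylbut-2-en-1-yl)bicyclo[3.3.1]non-3-ene-2,9-dione | CC[C@@H](C)C(=O)[C@]12C(=O)C=C(O)[C@](CC=C(C)C)(C[C@@H](CC=C(C)C)C1(C)C)C2=O | intermediate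
17 | 3-methylbutane-1,3-diol | CC(C)(O)CCO | starting material
18 | 3-hydroxy-3-methylbutanal | CC(C)(O)CC=O | intermediate
19 | C3 (3-hydroxy-3-methylbutylidene) trione from 16 (stereocentres as in 16, alkene geometry undefined) | CC[C@@H](C)C(=O)[C@]12C(=O)C(=CCC(C)(C)O)C(=O)[C@](CC=C(C)C)(C[C@@H](CC=C(C)C)C1(C)C)C2=O | intermediate
20 | (1S,5S,7R)-4-hydroxy-3-(3-hydroxy-3-methylbutyl)-8,8-dimethyl-1-[(2R)-2-methylbutanoyl]-5,7-bis(3-methylbut-2-en-1-yl)bicyclo[3.3.1]non-3-ene-2,9-dione (CNP0326306.1) | CC[C@@H](C)C(=O)[C@]12C(=O)C(CCC(C)(C)O)=C(O)[C@](CC=C(C)C)(C[C@@H](CC=C(C)C)C1(C)C)C2=O | target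

**Step count**

Total: 12 steps. Longest linear sequence: 8 steps (steps 4, 5, 6, 7, 8, 9, 10, 12, from 3-methylbut-2-enoyl chloride).

**Steps most likely to fail**

1. Step 9 (the proposed new method). The triacylmethane carbon C1 may be too weak a nucleophile. The C8 cation could then be lost to irreversible O-capture, elimination or attack by the C7 prenyl alkene, protonation of the prenyl alkenes could lead to pyran rings, or closure could drift toward C3.
Fallback (known chemistry), setting out from 3 and returning at 16: the ring is closed before the ketone side chain is on it, and the acyl group is added at the bridgehead afterwards. Mono-C-prenylation of 3 with 5 (aq. KOH, 0 °C) would give methyl 2,4,6-trihydroxy-3-(3-methylbut-2-en-1-yl)benzoate F1. Dearomative alkylation with 12 (LiN(SiMe3)2, THF) and separation of the ring epimers would give the 5-unsubstituted lavandulyl prenyl dienone ester F2. Formic acid closure, now at an unacylated enol carbon as in the established cases, would give the C1–H bicyclic ester F3. O-Methylation (Me3SiCHN2, MeOH/toluene, keeping the C4 methyl ether) would give the vinylogous ester F4. Bridgehead lithiation (LiN(iPr)2, THF, −78 °C) and acylation with 2 would give the C1-acylated enol ether F5. LiCl in wet DMSO at 120 °C would then remove the O-methyl and methoxycarbonyl groups together, giving 16.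

2. Step 8. O-Alkylation or E2 elimination of the β-branched triflate may outrun C-alkylation at the fully substituted ring carbon, and the unselective formation of C5 may leave epimers that are hard to separate.
Fallback, setting out from 4 and returning at 13: the order of the two alkylations is reversed, so that the slow electrophile meets an unsubstituted ring carbon and the quaternary centre is made with the reactive allylic bromide. Alkylation of 4 with 12 (LiN(SiMe3)2, THF, 0 °C to rt) would give the lavandulyl arene methyl 2,4,6-trihydroxy-3-[(2R)-2-methylbutanoyl]-5-lavandulylbenzoate F6. Dearomative C-prenylation with 5 (LiN(SiMe3)2, THF, 0 °C), a well-established reaction for alkylated acylphloroglucinols, would then give 13 after separation of the C5 epimers.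

3. Step 12. The β-hydroxy aldehyde may dehydrate or undergo retro-aldol cleavage under amine catalysis, and the alkylidene intermediate may cyclise through its hydroxyl group before hydride transfer.
Fallback, setting out from 16 and returning at 20: the side chain is built in two stages without the sensitive aldehyde. Michael addition of 16 to methyl vinyl ketone (cat. Et3N, THF, rt) would give the 3-(3-oxobutyl) trione F7. Addition of MeMgBr (excess, THF, −78 to 0 °C, with CeCl3 if needed) should then hit only the unhindered methyl ketone, because the first equivalent turns the β-diketone into its enolate and the C9 and side-chain ketones are flanked by quaternary carbons; this gives 20.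

**Further compounds**

F1 | step 9 | methyl 2,4,6-trihydroxy-3-(3-methylbut-2-en-1-yl)benzoate | COC(=O)c1c(O)cc(O)c(CC=C(C)C)c1O
F2 | step 9 | 5-unsubstituted lavandulyl prenyl dienone ester (13 without the 2-methylbutanoyl group, same C5 and C7 configuration) | COC(=O)C1=C(O)[C@](CC=C(C)C)(C[C@@H](CC=C(C)C)C(C)=C)C(=O)C=C1O
F3 | step 9 | C1–H bicyclic ester (14 with H in place of the C1 acyl group) | [H][C@]12C(=O)C(C(=O)OC)=C(O)[C@](CC=C(C)C)(C[C@@H](CC=C(C)C)C1(C)C)C2=O
F4 | step 9 | C4 methyl enol ether of F3 | [H][C@]12C(=O)C(C(=O)OC)=C(OC)[C@](CC=C(C)C)(C[C@@H](CC=C(C)C)C1(C)C)C2=O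
F5 | step 9 | C1-[(2R)-2-methylbutanoyl] C4 methyl enol ether (O-methyl derivative of 14) | CC[C@@H](C)C(=O)[C@]12C(=O)C(C(=O)OC)=C(OC)[C@](CC=C(C)C)(C[C@@H](CC=C(C)C)C1(C)C)C2=O
F6 | step 8 | methyl 2,4,6-trihydroxy-3-[(2R)-2-methylbutanoyl]-5-lavandulylbenzoate (lavandulyl centre as in 11) | CC[C@@H](C)C(=O)c1c(O)c(C[C@@H](CC=C(C)C)C(C)=C)c(O)c(C(=O)OC)c1O
F7 | step 12 | 3-(3-oxobutyl) trione (16 carrying CH2CH2COCH3 at C3) | CC[C@@H](C)C(=O)[C@]12C(=O)C(CCC(C)=O)=C(O)[C@](CC=C(C)C)(C[C@@H](CC=C(C)C)C1(C)C)C2=O
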